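## The problem

Locants: rings B and C use chroman-4-one numbering (O1, C2–C4, C4a, C5–C8, C8a). Ring A is primed, with C1′ at the methylene bridge, C3′ at the isobutyryl group and C5′ at the methyl group.

The target 28 is two fully substituted phloroglucinol rings joined by one methylene carbon. Ring A has hydroxyls at C2′, C4′ and C6′, an isobutyryl group at C3′ and a methyl group at C5′. Ring B has the bridge at C8, a methyl group at C6, free hydroxyls at C5 and C7, and its third oxygen is O1 of the fused 2,2-dimethylpyran-4-one (ring C). There is no stereocentre, so the task is purely regiochemical: twelve aromatic positions, none left as C–H, must each receive the right group. On ring B the three oxygens of a free phloroglucinol are nearly equivalent, yet only the one at C8a may close ring C and the bridge must sit at C8, not C6. The molecule is sensitive in three ways: the electron-rich diarylmethane can lose or exchange its benzyl group after ipso protonation, ring C can open by retro-oxa-Michael reaction and re-close on the C5 oxygen once that is free, and the polyphenol is easily oxidised. The enabling feature is the strict O–C–O–C–O–C alternation around ring B. C8a–O, C7–O and C5–O can be traced to three different functional groups (a ketene carbonyl, a silyl ynol ether and an ethyl enol ether), and C8, lying between the first two, is the nucleophilic carbon of an ynol ether that can carry ring A as a benzyl group.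

## Retrosynthesis

**28 ⇒ 27.** The last operation cuts only O–alkyl bonds: three O–CH3 bonds on ring A and the O–ethyl bond at C5. Methyl ethers are chosen for ring A because they must survive amide base, peroxide anion, 110 °C and strong acid. The C5 ethyl ether also prevents ring C from forming on, or migrating to, the C5 oxygen, so it is removed only at the very end. The forward step must cleave four ethers without opening ring C.

**27 ⇒ 24 + 25.** Ring C is removed by cutting C4a–C4 and O1–C2, which returns resorcinol 24 and 3-methylbut-2-enoic acid 25. In 24, C4a is the only aromatic C–H in the molecule, since ring A is fully substituted and carries a ketone. C8a–OH is the only hydroxyl ortho to C4a, because C5 is an ether and C7–OH is para. A Friedel–Crafts acylation followed by oxa-Michael closure therefore has one possible outcome. Keeping the isobutyryl group on ring A from the start is what makes this cut safe; a ring A with a free position would compete for the acylating agent.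

**24 ⇒ 23.** The C7 silyl ether is removed separately so that the substrate of the acid step is a defined compound.

**23 ⇒ 11 + 18 (key cut).** Ring B is taken apart at C8a–C8, C7–C6 and C8a–C4a, giving siloxyalkyne 11 and cyclobutenone 18. The neighbouring cut, a Friedel–Crafts benzylation that forms the C8–CH2 bond on a preformed ring B, would have to choose between C8 and C6 and between near-equivalent hydroxyls. This cut instead assigns each oxygen its own origin: the ketene oxygen becomes the free C8a–OH, the ynol oxygen becomes the C7 silyl ether, and the enol-ether oxygen becomes the C5 ethyl ether. A hexasubstituted benzene is reduced to a four-carbon and a two-carbon piece, with ring A carried as a spectator benzyl group. The forward reaction needs only the correct orientation of one ketene–alkyne (2+2) addition.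

**18 ⇒ 17 ⇒ 14 + 15; 14 ⇒ 12.** The cyclobutenone comes from 4,4-dichlorocyclobutenone 17 by reductive dechlorination. Compound 17 is the (2+2) adduct of 1-ethoxyprop-1-yne 14 with dichloroketene 16, generated from trichloroacetyl chloride 15. Ynol ether 14 is made by methylating ethoxyacetylene 12. The polarity of the ynol ether places methyl at C2 and ethoxy at C3 of the cyclobutenone.

**11 ⇒ 8.** The siloxyalkyne is cut at O–Si and C(sp)–O, back to terminal alkyne 8 by way of lithium ynolate 10. Ester homologation through a dibromomethyl ketone would be the obvious alternative, but it needs LiCHBr2 and excess butyllithium, which the ring-A ketone would not survive. Oxidising a lithium acetylide with lithium tert-butyl peroxide needs only LiHMDS, toward which the hindered, twisted ketone should be inert. The triisopropylsilyl group is chosen because its ynol ethers are isolable and thermally robust.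

**8 ⇒ 7 ⇒ 4 + 5; 4 ⇒ 3 ⇒ 1 + 2.** The propargyl arene comes from benzylic chloride 4 and ethynyltrimethylsilane 5 by a ketone-tolerant Negishi coupling through zinc reagent 6, then desilylation. Chloride 4 is made by chloromethylating the single free position of ketone 3. Ketone 3 is the Friedel–Crafts product of 2,4,6-trimethoxytoluene 1 and 2-methylpropanoyl chloride 2; the two free positions of 1 are equivalent.

## Roads not taken

**Alternative 1:** The cut is at the C4′–O and C5–O bonds. The tri-O-acetate A2, lacking both hydroxyls, would be treated with Pd(OAc)2 and K2S2O8 in CF3CO2H/(CF3CO)2O. Each ketone directs palladation of its ortho C–H (C4′–H and C5–H), and the trifluoroacetates hydrolyse on work-up to give A1.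
- Merits: A2 has only two oxygens per ring, both ketones act as directing groups, and A1 needs only mild acetate methanolysis to reach 28. That final deprotection is clearly gentler than the BBr3 step of the chosen plan.
- Weak points: both C–H bonds are flanked on both sides. The ring-A ketone sits between an acetate and the reacting carbon and is twisted out of plane, which disfavours a coplanar palladacycle. Acetates can scramble in trifluoroacetic acid. Persulfate can oxidise the doubly benzylic methylene and the electron-rich rings. Two such oxidations must succeed on one molecule.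
- Comparison: A2 is itself a pair of pentasubstituted rings needing the same regiocontrol at C8 and C8a, so the main problem is postponed, not solved. The chosen plan accepts a harsher deprotection in exchange for never oxidising an electron-rich advanced intermediate and for having all oxygens in place from the building blocks.

**Alternative 2:** The cut removes all of ring C (C8a–O1, C4a–C4, O1–C2). Fluoride (CsF, hot THF) would release aryne A5 from ortho-silylaryl triflate A4. The carboxylate of acid 25 adds at C8a, the aryl anion at C4a captures the acyl group, and the freed phenoxide closes ring C to give the penta-O-methyl compound A3.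
- Merits: ring C forms without strong acid while the fragile bridge is present, which is better than step 11 of the chosen plan. The C5 methoxy group should direct the nucleophile to C8a.
- Weak points: A4 is a hexasubstituted benzene. Making it presupposes a ring B with a free C8a hydroxyl next to an unsubstituted C4a, and then needs ortho-silylation and triflation. The aryne is flanked by a methoxy and a bulky benzyl group. The insertion must work with a β,β-disubstituted acrylic acid. A3 still needs fivefold demethylation.
- Comparison: this is a longer end-game for the same intermediate type, not a solution to ring B. The chosen plan acylates the phenol directly in one step and answers the acid risk with a base-mediated fallback.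

**Alternative 3:** The cut is at C2′–C3′ of ring A. Mg(OMe)2 in methanol would open 4-hydroxypyran-2-one A7 to the chelated triketo ester A8. The methylene between the two ketones then attacks the ester carbon in a Claisen condensation to give the 5,7-di-O-methyl compound A6.
- Merits: ring A arrives with its three hydroxyls free and its acyl group in place, so ring A needs no demethylation. In protecting-group economy on ring A this is better than the chosen plan.
- Weak points: ring B with its 5,7-dimethoxy pattern, the bridge at C8 and ring C on the correct oxygen must still be built regioselectively beforehand. A8 has substituents on both internal carbons, which slows enolisation and opens aldol and re-lactonisation pathways. Ring C is exposed to methoxide. The last step is still a Lewis-acid demethylation at C5 and C7, now next to a free acylphloroglucinol that makes bridge scission easier.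
- Comparison: it simplifies ring A, which is the easy ring, and leaves ring B unsolved. The chosen plan spends its key step on ring B and pays with three extra methyl ethers to remove.

Key step: step 9

Assumption: the 3′-ketone, flanked by two ortho methoxy groups and an isopropyl group, is taken to be inert to LiHMDS and alkynylzinc reagents at low temperature, as doubly ortho-substituted aryl ketones normally are; the target is achiral, so no stereocontrol is needed.

## Route

Step 1
Reactants: 1 2,4,6-trimethoxytoluene; 2 2-methylpropanoyl chloride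
Product: 3 2-methyl-1-(2,4,6-trimethoxy-3-methylphenyl)propan-1-one
Conditions: TiCl4, CH2Cl2, −20 → 0 °C
Reagents that add atoms: none
Why: Friedel–Crafts acylation; the two free positions of 1 are equivalent and the first acyl group deactivates the ring against a second. A mild Lewis acid at low temperature should avoid cleavage of the methoxy groups ortho to the new ketone.

Step 2
Reactants: 3 2-methyl-1-(2,4,6-trimethoxy-3-methylphenyl)propan-1-one
Product: 4 1-[3-(chloromethyl)-2,4,6-trimethoxy-5-methylphenyl]-2-methylpropan-1-one
Conditions: MOMCl (excess), SnCl4, CH2Cl2, 0 °C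
Reagents that add atoms: chloromethyl methyl ether, COCCl
Why: Blanc-type chloromethylation at the only remaining aromatic C–H, which is activated by three methoxy groups. Excess electrophile should outrun benzylation of unreacted 3 by the product.

Step 3
Reactants: 4 1-[3-(chloromethyl)-2,4,6-trimethoxy-5-methylphenyl]-2-methylpropan-1-one; 5 ethynyltrimethylsilane
Product: 7 2-methyl-1-[2,4,6-trimethoxy-3-methyl-5-[3-(trimethylsilyl)prop-2-ynyl]phenyl]propan-1-one, via alkynylzinc bromide 6 (not isolated)
Conditions: 5, n-BuLi, THF, −78 °C; ZnBr2, → 0 °C; then 4, PdCl2(DPEphos) (cat., DPEphos = bis(2-diphenylphosphinophenyl) ether), THF, rt → 40 °C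
Reagents that add atoms: none
Why: Negishi coupling of a benzylic chloride with an alkynylzinc reagent: oxidative addition of the C–Cl bond to zerovalent palladium, transmetalation and reductive elimination form the C(sp3)–C(sp) bond. The organozinc does not add to the hindered ketone, and the silyl cap prevents a second coupling.

Step 4
Reactants: 7 2-methyl-1-[2,4,6-trimethoxy-3-methyl-5-[3-(trimethylsilyl)prop-2-ynyl]phenyl]propan-1-one
Product: 8 2-methyl-1-[2,4,6-trimethoxy-3-methyl-5-(prop-2-ynyl)phenyl]propan-1-one
Conditions: K2CO3 (cat.), MeOH, 0 °C → rt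
Reagents that add atoms: none
Why: Methoxide-catalysed protodesilylation of the alkynylsilane. It is kept cold and short so that the benzylic propargyl unit does not isomerise to the allene.

Step 5
Reactants: 8 2-methyl-1-[2,4,6-trimethoxy-3-methyl-5-(prop-2-ynyl)phenyl]propan-1-one
Product: 11 2-methyl-1-[2,4,6-trimethoxy-3-methyl-5-[3-[tri(propan-2-yl)silyloxy]prop-2-ynyl]phenyl]propan-1-one, via lithium acetylide 9 (not isolated), via lithium ynolate 10 (not isolated)
Conditions: LiHMDS, THF, −78 °C; t-BuOOLi (from t-BuOOH and LiHMDS), −78 → 0 °C; TIPSOTf, −78 → 0 °C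
Reagents that add atoms: tert-butyl hydroperoxide, CC(C)(C)OO; triisopropylsilyl trifluoromethanesulfonate, CC(C)[Si](C(C)C)(C(C)C)OS(=O)(=O)C(F)(F)F
Why: Oxidation of a lithium acetylide by lithium tert-butyl peroxide to the ynolate, followed by O-silylation with a bulky silyl triflate. LiHMDS should remove the acetylenic proton much faster than the hindered methine beside the twisted ketone, and no carbon nucleophile that could add to the ketone is present.

Step 6
Reactants: 12 ethoxyacetylene
Product: 14 1-ethoxyprop-1-yne, via lithium ethoxyacetylide 13 (not isolated)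
Conditions: n-BuLi, THF, −78 °C; MeI, DMPU, −78 °C → rt
Reagents that add atoms: iodomethane, CI
Why: SN2 methylation of the lithium acetylide in a dipolar cosolvent. The volatile product is distilled and used as a solution.

Step 7
Reactants: 14 1-ethoxyprop-1-yne; 15 trichloroacetyl chloride
Product: 17 4,4-dichloro-3-ethoxy-2-methylcyclobut-2-en-1-one, via dichloroketene 16 (not isolated)
Conditions: Zn–Cu couple, Et2O–DME, 0 °C → rt
Reagents that add atoms: none
Why: Ketene–alkyne (2+2) cycloaddition. The electron-rich β-carbon of the ynol ether bonds to the ketene carbonyl carbon, so methyl ends at C2 and ethoxy at C3; DME binds the ZnCl2 formed and protects the ynol ether.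

Step 8
Reactants: 17 4,4-dichloro-3-ethoxy-2-methylcyclobut-2-en-1-one
Product: 18 3-ethoxy-2-methylcyclobut-2-en-1-one
Conditions: Zn dust, AcOH, TMEDA, EtOH, 0 °C
Reagents that add atoms: none
Why: Stepwise reductive removal of the two α-chlorines through zinc enolates under buffered conditions. Ethanol as solvent makes any alkoxy exchange on the vinylogous ester degenerate.

Step 9
Reactants: 11 2-methyl-1-[2,4,6-trimethoxy-3-methyl-5-[3-[tri(propan-2-yl)silyloxy]prop-2-ynyl]phenyl]propan-1-one; 18 3-ethoxy-2-methylcyclobut-2-en-1-one
Product: 23 1-[3-[[4-ethoxy-6-hydroxy-3-methyl-2-[tri(propan-2-yl)silyloxy]phenyl]methyl]-2,4,6-trimethoxy-5-methylphenyl]-2-methylpropan-1-one, via vinylketene 19 (not isolated), via vinylcyclobutenone 20 (not isolated), via dienylketene 21 (not isolated), via cyclohexadienone 22 (not isolated)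
Conditions: PhMe, 110 °C (sealed tube), slight excess of 18
Reagents that add atoms: none
Why: Danheiser benzannulation; the closest known reaction type is the formation of resorcinol monosilyl ethers from cyclobutenones and trialkylsiloxyalkynes. Four-electron electrocyclic opening of 18 gives vinylketene 19, whose ketene carbon is attacked by the benzyl-bearing β-carbon of ynol ether 11 in a (2+2) cycloaddition (bonds C8a–C8 and C7–C6) to give 4-vinylcyclobutenone 20. A second four-electron opening gives dienylketene 21, and ring B closes by thermal six-electron disrotatory electrocyclisation (bond C8a–C4a) to cyclohexadienone 22, which tautomerises irreversibly to phenol 23. No stereocentre survives: the quaternary carbon of 20 forms racemic and becomes sp2 again, and reversible opening of 20 funnels material through the dienylketene geometry that can cyclise. The selectivity needed is the orientation of the (2+2) step; the oxygen lone pair of the siloxyalkyne makes the carbon bearing the ring-A benzyl group nucleophilic and pairs it with the ketene carbonyl carbon, placing the oxygens 1,3,5 and the bridge at C8. The former ketene oxygen emerges as the only free hydroxyl (C8a), next to the only C–H (C4a), while C7 is a silyl ether and C5 an ethyl ether. Ring A is a fully substituted spectator whose twisted ketone should not react with ketenes or ynol ethers under neutral thermal conditions.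

Step 10
Reactants: 23 1-[3-[[4-ethoxy-6-hydroxy-3-methyl-2-[tri(propan-2-yl)silyloxy]phenyl]methyl]-2,4,6-trimethoxy-5-methylphenyl]-2-methylpropan-1-one
Product: 24 1-[3-[(4-ethoxy-2,6-dihydroxy-3-methylphenyl)methyl]-2,4,6-trimethoxy-5-methylphenyl]-2-methylpropan-1-one
Conditions: TBAF, AcOH, THF, 0 °C
Reagents that add atoms: none
Why: Fluoride cleavage of the aryl silyl ether. Acetic acid buffers the electron-rich phenoxide against air oxidation.

Step 11
Reactants: 24 1-[3-[(4-ethoxy-2,6-dihydroxy-3-methylphenyl)methyl]-2,4,6-trimethoxy-5-methylphenyl]-2-methylpropan-1-one; 25 3-methylbut-2-enoic acid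
Product: 27 5-ethoxy-7-hydroxy-2,2,6-trimethyl-8-[[2,4,6-trimethoxy-3-methyl-5-(2-methylpropanoyl)phenyl]methyl]-2,3-dihydrochromen-4-one, via aryl enone 26 (not isolated)
Conditions: MeSO3H, P2O5 (Eaton's reagent), 40 → 60 °C
Reagents that add atoms: none
Why: Friedel–Crafts acylation at C4a, the only aromatic C–H in the molecule, followed by 6-endo oxa-Michael addition of the C8a hydroxyl to enone 26. C5 is etherified and the C7 hydroxyl is para to the acyl group, so only one pyranone can form.

Step 12
Reactants: 27 5-ethoxy-7-hydroxy-2,2,6-trimethyl-8-[[2,4,6-trimethoxy-3-methyl-5-(2-methylpropanoyl)phenyl]methyl]-2,3-dihydrochromen-4-one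
Product: 28 5,7-dihydroxy-2,2,6-trimethyl-8-[[2,4,6-trihydroxy-3-methyl-5-(2-methylpropanoyl)phenyl]methyl]-2,3-dihydrochromen-4-one (target)
Conditions: BBr3 (excess), CH2Cl2, −78 °C → rt; then MeOH/H2O, 0 °C
Reagents that add atoms: none
Why: Lewis-acid ether cleavage, with bromide attacking the O-alkyl carbon of each boron-complexed ether. The three ethers beside a carbonyl (C5, C2′, C4′) should go first by chelation, and excess reagent removes the C6′ methyl ether.

## Compound list

1 | 2,4,6-trimethoxytoluene | COc1cc(OC)c(C)c(OC)c1 | starting material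
2 | 2-methylpropanoyl chloride | CC(C)C(=O)Cl | starting material
3 | 2-methyl-1-(2,4,6-trimethoxy-3-methylphenyl)propan-1-one | COc1cc(OC)c(C(=O)C(C)C)c(OC)c1C | intermediate
4 | 1-[3-(chloromethyl)-2,4,6-trimethoxy-5-methylphenyl]-2-methylpropan-1-one | COc1c(CCl)c(OC)c(C(=O)C(C)C)c(OC)c1C | intermediate
5 | ethynyltrimethylsilane | C#C[Si](C)(C)C | starting material
6 | [2-(trimethylsilyl)ethynyl]zinc bromide | C[Si](C)(C)C#C[Zn]Br | intermediate (not isolated)
7 | 2-methyl-1-[2,4,6-trimethoxy-3-methyl-5-[3-(trimethylsilyl)prop-2-ynyl]phenyl]propan-1-one | COc1c(CC#C[Si](C)(C)C)c(OC)c(C(=O)C(C)C)c(OC)c1C | intermediate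
8 | 2-methyl-1-[2,4,6-trimethoxy-3-methyl-5-(prop-2-ynyl)phenyl]propan-1-one | COc1c(CC#C)c(OC)c(C(=O)C(C)C)c(OC)c1C | intermediate
9 | lithium acetylide of 8 | COc1c(CC#[C-])c(OC)c(C(=O)C(C)C)c(OC)c1C.[Li+] | intermediate (not isolated)
10 | lithium 3-[2,4,6-trimethoxy-3-methyl-5-(2-methylpropanoyl)phenyl]prop-1-yn-1-olate | COc1c(CC#C[O-])c(OC)c(C(=O)C(C)C)c(OC)c1C.[Li+] | intermediate (not isolated)
11 | 2-methyl-1-[2,4,6-trimethoxy-3-methyl-5-[3-[tri(propan-2-yl)silyloxy]prop-2-ynyl]phenyl]propan-1-one | COc1c(C)c(OC)c(CC#CO[Si](C(C)C)(C(C)C)C(C)C)c(OC)c1C(=O)C(C)C | intermediate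
12 | ethoxyacetylene | CCOC#C | starting material
13 | lithium ethoxyacetylide | CCOC#[C-].[Li+] | intermediate (not isolated)
14 | 1-ethoxyprop-1-yne | CCOC#CC | intermediate
15 | trichloroacetyl chloride | ClC(=O)C(Cl)(Cl)Cl | starting material
16 | dichloroketene | ClC(Cl)=C=O | intermediate (not isolated)
17 | 4,4-dichloro-3-ethoxy-2-methylcyclobut-2-en-1-one | CCOC1=C(C)C(=O)C1(Cl)Cl | intermediate
18 | 3-ethoxy-2-methylcyclobut-2-en-1-one | CCOC1=C(C)C(=O)C1 | intermediate
19 | 3-ethoxy-2-methylbuta-1,3-dien-1-one | C=C(OCC)C(C)=C=O | intermediate (not isolated)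
20 | 4-(1-ethoxyethenyl)-4-methyl-3-[tri(propan-2-yl)silyloxy]-2-[[2,4,6-trimethoxy-3-methyl-5-(2-methylpropanoyl)phenyl]methyl]cyclobut-2-en-1-one (racemic) | C=C(OCC)C1(C)C(O[Si](C(C)C)(C(C)C)C(C)C)=C(Cc2c(OC)c(C)c(OC)c(C(=O)C(C)C)c2OC)C1=O | intermediate (not isolated)
21 | (3E)-5-ethoxy-4-methyl-3-[tri(propan-2-yl)silyloxy]-2-[[2,4,6-trimethoxy-3-methyl-5-(2-methylpropanoyl)phenyl]methyl]hexa-1,3,5-trien-1-one | C=C(OCC)/C(C)=C(\C(Cc1c(OC)c(C)c(OC)c(C(=O)C(C)C)c1OC)=C=O)O[Si](C(C)C)(C(C)C)C(C)C | intermediate (not isolated)
22 | 5-ethoxy-4-methyl-3-[tri(propan-2-yl)silyloxy]-2-[[2,4,6-trimethoxy-3-methyl-5-(2-methylpropanoyl)phenyl]methyl]cyclohexa-2,4-dien-1-one | CCOC1=C(C)C(O[Si](C(C)C)(C(C)C)C(C)C)=C(Cc2c(OC)c(C)c(OC)c(C(=O)C(C)C)c2OC)C(=O)C1 | intermediate (not isolated)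
23 | 1-[3-[[4-ethoxy-6-hydroxy-3-methyl-2-[tri(propan-2-yl)silyloxy]phenyl]methyl]-2,4,6-trimethoxy-5-methylphenyl]-2-methylpropan-1-one | COc1c(C)c(OC)c(Cc2c(O)cc(OCC)c(C)c2O[Si](C(C)C)(C(C)C)C(C)C)c(OC)c1C(=O)C(C)C | intermediate
24 | 1-[3-[(4-ethoxy-2,6-dihydroxy-3-methylphenyl)methyl]-2,4,6-trimethoxy-5-methylphenyl]-2-methylpropan-1-one | COc1c(C)c(OC)c(Cc2c(O)cc(OCC)c(C)c2O)c(OC)c1C(=O)C(C)C | intermediate
25 | 3-methylbut-2-enoic acid | CC(C)=CC(=O)O | starting material
26 | 1-[3-[[4-ethoxy-2,6-dihydroxy-5-methyl-3-(3-methylbut-2-enoyl)phenyl]methyl]-2,4,6-trimethoxy-5-methylphenyl]-2-methylpropan-1-one | CCOc1c(C)c(O)c(Cc2c(OC)c(C)c(OC)c(C(=O)C(C)C)c2OC)c(O)c1C(=O)C=C(C)C | intermediate (not isolated)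
27 | 5-ethoxy-7-hydroxy-2,2,6-trimethyl-8-[[2,4,6-trimethoxy-3-methyl-5-(2-methylpropanoyl)phenyl]methyl]-2,3-dihydrochromen-4-one | CCOc1c(C)c(O)c(Cc2c(OC)c(C)c(OC)c(C(=O)C(C)C)c2OC)c2OC(C)(C)CC(=O)c12 | intermediate
28 | 5,7-dihydroxy-2,2,6-trimethyl-8-[[2,4,6-trihydroxy-3-methyl-5-(2-methylpropanoyl)phenyl]methyl]-2,3-dihydrochromen-4-one | Cc1c(O)c(Cc2c(O)c(C)c(O)c3c2OC(C)(C)CC3=O)c(O)c(C(=O)C(C)C)c1O | target

## Step count and weak points

Total: 12 steps. Longest linear sequence: 9 steps (steps 1–5 and 9–12). The cyclobutenone branch (steps 6–8) joins at step 9.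

**Step 9 (key step).** The most likely failure is slow electrocyclic opening of the vinylogous-ester cyclobutenone compared with thermal decay of the partners. A second risk is capture of ketene 19 by the product phenol through O-acylation. A 3-alkoxy cyclobutenone is the less common partner in this reaction, and its donor group stabilises the four-membered ring. The fallback sets out from siloxyalkyne 11 and generates the same ketene at room temperature by a photochemical Wolff rearrangement. Ethyl vinyl ether would be lithiated to (1-ethoxyethenyl)lithium F1 and acylated with N-methoxy-N-methylpropanamide to give 2-ethoxypent-1-en-3-one F2. Trifluoroacetylation (LiHMDS, CF3CO2CH2CF3) would give 2-ethoxy-6,6,6-trifluoro-4-methylhex-1-ene-3,5-dione F3, and diazo transfer with methanesulfonyl azide and Et3N would give 4-diazo-2-ethoxypent-1-en-3-one F4. Irradiating F4 with 11 should give 19 by migration of the ethoxyvinyl group, then 20; brief warming carries 20 through 21 and 22, and the route is rejoined at 23.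

**Step 5.** Deprotonation may compete at the benzylic propargylic CH2 (propargyl–allene isomerisation) or at the ketone α-carbon, so the acetylide forms incompletely or an enolate is silylated. The fallback sets out from chloride 4 and lithium ethoxyacetylide 13 and replaces the silyl ynol ether by an ethyl one. Compound 13 with ZnCl2 would give (ethoxyethynyl)zinc chloride F5, and Negishi coupling with 4 would give 1-[3-(3-ethoxyprop-2-ynyl)-2,4,6-trimethoxy-5-methylphenyl]-2-methylpropan-1-one F6. Benzannulation of F6 with 18 would give 1-[3-[(2,4-diethoxy-6-hydroxy-3-methylphenyl)methyl]-2,4,6-trimethoxy-5-methylphenyl]-2-methylpropan-1-one F7. Acylation and closure with 25 would give 5,7-diethoxy-2,2,6-trimethyl-8-[[2,4,6-trimethoxy-3-methyl-5-(2-methylpropanoyl)phenyl]methyl]-2,3-dihydrochromen-4-one F8, and BBr3 would return the route at 28. The cost is that ethyl ynol ethers lose ethene above about 100 °C, so this variant would need the lowest workable temperature.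

**Step 11.** Hot strong acid may protonate ring B at C8 and expel the ring-A benzyl cation (loss or migration of the bridge). The hindered ring-A ketone may be deacylated, and conjugate alkylation leading to a dihydrocoumarin may compete with acylation. The fallback sets out from 24 and closes ring C under base. C-Acetylation at C4a with acetic anhydride and BF3·OEt2 at room temperature would give 1-[3-[(3-acetyl-4-ethoxy-2,6-dihydroxy-5-methylphenyl)methyl]-2,4,6-trimethoxy-5-methylphenyl]-2-methylpropan-1-one F9. Kabbe condensation of F9 with acetone and pyrrolidine (enamine aldol, then oxa-Michael closure) would rejoin the route at 27.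

**Step 12.** Once the C5 ether has fallen, BBr3 or the HBr formed from free phenols may open ring C by retro-oxa-Michael reaction, and re-closure on the C5 oxygen would give the isomeric chromanone; HBr may also split the bridge. The fallback sets out from 27 and divides the deprotection into two low-temperature stages with different mechanisms. BCl3 in CH2Cl2 at −78 → 0 °C would first remove only the three carbonyl-chelated ethers to give 5,7-dihydroxy-8-[[2,4-dihydroxy-6-methoxy-5-methyl-3-(2-methylpropanoyl)phenyl]methyl]-2,2,6-trimethyl-2,3-dihydrochromen-4-one F10. The remaining unchelated methyl ether would then be cleaved by iodide attack on its BCl3 complex (BCl3, n-Bu4NI, −78 → 0 °C), returning at 28.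

**Step 2.** The product chloride may benzylate unreacted 3 under the Lewis acid, giving a diarylmethane. The fallback sets out from 3 and introduces the carbon at the aldehyde oxidation level. Rieche formylation (Cl2CHOMe, TiCl4) would give 2,4,6-trimethoxy-3-methyl-5-(2-methylpropanoyl)benzaldehyde F11. NaBH4 should reduce the aldehyde selectively over the hindered ketone to 1-[3-(hydroxymethyl)-2,4,6-trimethoxy-5-methylphenyl]-2-methylpropan-1-one F12, and SOCl2 would return the route at 4.

**Step 7.** ZnCl2 may polymerise the ynol ether, or an allylic chlorine shift may occur in 17. The fallback sets out from 14 and uses ketene F13 (ethenone, from a ketene generator) in a direct (2+2) cycloaddition. This returns at 18 and bypasses 17 and the dechlorination.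

## Further compounds

F1 | step 9 | (1-ethoxyethenyl)lithium | [Li]C(=C)OCC
F2 | step 9 | 2-ethoxypent-1-en-3-one | CCC(=O)C(=C)OCC
F3 | step 9 | 2-ethoxy-6,6,6-trifluoro-4-methylhex-1-ene-3,5-dione | C=C(OCC)C(=O)C(C)C(=O)C(F)(F)F
F4 | step 9 | 4-diazo-2-ethoxypent-1-en-3-one | CC(=[N+]=[N-])C(=O)C(=C)OCC
F5 | step 5 | (ethoxyethynyl)zinc chloride | CCOC#C[Zn]Cl
F6 | step 5 | 1-[3-(3-ethoxyprop-2-ynyl)-2,4,6-trimethoxy-5-methylphenyl]-2-methylpropan-1-one | CCOC#CCc1c(OC)c(C)c(OC)c(C(=O)C(C)C)c1OC
F7 | step 5 | 1-[3-[(2,4-diethoxy-6-hydroxy-3-methylphenyl)methyl]-2,4,6-trimethoxy-5-methylphenyl]-2-methylpropan-1-one | CCOc1cc(O)c(Cc2c(OC)c(C)c(OC)c(C(=O)C(C)C)c2OC)c(OCC)c1C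
F8 | step 5 | 5,7-diethoxy-2,2,6-trimethyl-8-[[2,4,6-trimethoxy-3-methyl-5-(2-methylpropanoyl)phenyl]methyl]-2,3-dihydrochromen-4-one | CCOc1c(C)c(OCC)c(Cc2c(OC)c(C)c(OC)c(C(=O)C(C)C)c2OC)c2OC(C)(C)CC(=O)c12
F9 | step 11 | 1-[3-[(3-acetyl-4-ethoxy-2,6-dihydroxy-5-methylphenyl)methyl]-2,4,6-trimethoxy-5-methylphenyl]-2-methylpropan-1-one | CCOc1c(C)c(O)c(Cc2c(OC)c(C)c(OC)c(C(=O)C(C)C)c2OC)c(O)c1C(C)=O
F10 | step 12 | 5,7-dihydroxy-8-[[2,4-dihydroxy-6-methoxy-5-methyl-3-(2-methylpropanoyl)phenyl]methyl]-2,2,6-trimethyl-2,3-dihydrochromen-4-one | Cc1c(O)c(C(=O)C(C)C)c(O)c(Cc2c(O)c(C)c(O)c3c2OC(C)(C)CC3=O)c1OC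
F11 | step 2 | 2,4,6-trimethoxy-3-methyl-5-(2-methylpropanoyl)benzaldehyde | COc1c(C=O)c(OC)c(C(=O)C(C)C)c(OC)c1C
F12 | step 2 | 1-[3-(hydroxymethyl)-2,4,6-trimethoxy-5-methylphenyl]-2-methylpropan-1-one | COc1c(CO)c(OC)c(C(=O)C(C)C)c(OC)c1C
F13 | step 7 | ketene (ethenone) | C=C=O
A1 | alternative 1 | 2′,6′,7-tri-O-acetate of the target (C4′ and C5 hydroxyls free) | Cc1c(O)c(C(=O)C(C)C)c(OC(C)=O)c(Cc2c(OC(C)=O)c(C)c(O)c3c2OC(C)(C)CC3=O)c1OC(C)=O
A2 | alternative 1 | 2′,6′,7-tri-O-acetate lacking the C4′ and C5 hydroxyls | Cc1cc(C(=O)C(C)C)c(OC(C)=O)c(Cc2c(OC(C)=O)c(C)cc3c2OC(C)(C)CC3=O)c1OC(C)=O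
A3 | alternative 2 | 5,7-dimethoxy-2,2,6-trimethyl-8-[[2,4,6-trimethoxy-3-methyl-5-(2-methylpropanoyl)phenyl]methyl]-2,3-dihydrochromen-4-one (penta-O-methyl target) | COc1c(C)c(OC)c(Cc2c(OC)c(C)c(OC)c3c2OC(C)(C)CC3=O)c(OC)c1C(=O)C(C)C
A4 | alternative 2 | 3,5-dimethoxy-4-methyl-6-[[2,4,6-trimethoxy-3-methyl-5-(2-methylpropanoyl)phenyl]methyl]-2-(trimethylsilyl)phenyl trifluoromethanesulfonate | COc1c(C)c(OC)c(Cc2c(OC)c(C)c(OC)c(C(=O)C(C)C)c2OC)c(OS(=O)(=O)C(F)(F)F)c1[Si](C)(C)C
A5 | alternative 2 | C4a–C8a aryne derived from A4 | COC1=C(C)C(OC)=C(Cc2c(OC)c(C)c(OC)c(C(=O)C(C)C)c2OC)C#C1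
A6 | alternative 3 | 5,7-dimethoxy-2,2,6-trimethyl-8-[[2,4,6-trihydroxy-3-methyl-5-(2-methylpropanoyl)phenyl]methyl]-2,3-dihydrochromen-4-one (5,7-di-O-methyl target) | Cc1c(O)c(Cc2c(OC)c(C)c(OC)c3c2OC(C)(C)CC3=O)c(O)c(C(=O)C(C)C)c1O
A7 | alternative 3 | 3-[(5,7-dimethoxy-2,2,6-trimethyl-4-oxo-2,3-dihydrochromen-8-yl)methyl]-4-hydroxy-5-methyl-6-(3-methyl-2-oxobutyl)pyran-2-one | CC(C)C(=O)CC1=C(C)C(O)=C(Cc2c(OC)c(C)c(OC)c3c2OC(C)(C)CC3=O)C(=O)O1
A8 | alternative 3 | methyl 2-[(5,7-dimethoxy-2,2,6-trimethyl-4-oxo-2,3-dihydrochromen-8-yl)methyl]-4,8-dimethyl-3,5,7-trioxononanoate (configuration undefined) | COC(=O)C(Cc1c(OC)c(C)c(OC)c2c1OC(C)(C)CC2=O)C(=O)C(C)C(=O)CC(=O)C(C)C
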